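**Retrosynthetic overview**
1. Target 14 comes from tribenzyl acetate 13 (hydrogenolysis), and 13 from primary alcohol 12 (acetylation). The only ring made in the route is the oxolane; all three arenes are bought.
2. Oxolane 12 is cut at the C3–C4 bond to the open-chain epoxy cinnamyl ether 8. In the forward direction Cp2TiCl (trivalent titanium) opens the oxirane reductively and the radical closes the ring 5-exo-trig.
3. Enabling feature: C3 of the oxolane carries an exocyclic oxygen-bearing carbon (the CH2OAc), which is the footprint of a reductively opened terminal oxirane with the radical at C3. Its neighbour C4 carries an exocyclic CH2 bound to the guaiacyl ring, the footprint of a styrene acceptor; C3 and C4 are joined through C2–O1–C5, so the closure is 5-exo.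
4. Ether 8 comes from epoxy alcohol 3 and cinnamyl bromide 7 (Williamson). Alcohol 3 comes from aldehyde 1 by vinyl Grignard addition and Sharpless kinetic resolution, which sets the one stereocentre (C2) that relays to C3 and C4. Bromide 7 comes from aldehyde 4 (Horner–Wadsworth–Emmons, i-Bu2AlH, PBr3).

Key step: step 7

Remark: the phenols are carried as benzyl ethers throughout, and the benzylic radical formed after ring closure is assumed to end as C–H by reduction with a second Cp2TiCl and protonolysis on acidic work-up (hydrogen transfer from THF would give the same product).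

**Step 1**
Reactants: 1 3,4-bis(benzyloxy)benzaldehyde
Product: 2 rac-1-[3,4-bis(benzyloxy)phenyl]prop-2-en-1-ol
Conditions: CH2=CHMgBr (1.2 equiv), THF, −78 to 0 °C; aq. NH4Cl
Reagents that add atoms: vinylmagnesium bromide, C=C[Mg]Br
Why: Grignard 1,2-addition to a non-enolisable aryl aldehyde should give the allylic alcohol cleanly, and it is made racemic on purpose because step 2 resolves it.

**Step 2**
Reactants: 2 rac-1-[3,4-bis(benzyloxy)phenyl]prop-2-en-1-ol
Product: 3 (R)-[3,4-bis(benzyloxy)phenyl][(2S)-oxiran-2-yl]methanol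
Conditions: Ti(OiPr)4 (0.15 equiv), D-(−)-diisopropyl tartrate (0.18 equiv), t-BuOOH (0.45 equiv, anhydrous, isooctane), 4 Å MS, CH2Cl2, −20 °C, stopped below half conversion; aq. NaOH/brine; chromatography removes the unreacted (R)-enantiomer of 2
Reagents that add atoms: tert-butyl hydroperoxide, CC(C)(C)OO
Why: Sharpless kinetic resolution (titanium tartrate epoxidation of a secondary allylic alcohol): with the D-(−)-tartrate the (S)-carbinol should be the fast-reacting enantiomer and be epoxidised on the face that gives the erythro epoxy alcohol, so the carbinol centre that becomes C2 of the oxolane is set here by catalyst control, while the oxirane centre is only temporary.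

**Step 3**
Reactants: 4 4-(benzyloxy)-3-methoxybenzaldehyde
Product: 5 ethyl (2E)-3-[4-(benzyloxy)-3-methoxyphenyl]prop-2-enoate
Conditions: (EtO)2P(O)CH2CO2Et, NaH, THF, 0 °C to rt
Reagents that add atoms: triethyl phosphonoacetate, CCOC(=O)CP(=O)(OCC)OCC
Why: Horner–Wadsworth–Emmons olefination with a stabilised phosphonate anion should give the E-cinnamate under thermodynamic control of the addition step.

**Step 4**
Reactants: 5 ethyl (2E)-3-[4-(benzyloxy)-3-methoxyphenyl]prop-2-enoate
Product: 6 (2E)-3-[4-(benzyloxy)-3-methoxyphenyl]prop-2-en-1-ol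
Conditions: i-Bu2AlH (DIBAL-H, 2.2 equiv), CH2Cl2, −78 °C; aq. potassium sodium tartrate
Reagents that add atoms: none
Why: 1,2-reduction of a conjugated ester by the aluminium hydride at low temperature should give the allylic alcohol without touching the alkene or the benzyl ether.

**Step 5**
Reactants: 6 (2E)-3-[4-(benzyloxy)-3-methoxyphenyl]prop-2-en-1-ol
Product: 7 1-(benzyloxy)-4-[(1E)-3-bromoprop-1-en-1-yl]-2-methoxybenzene
Conditions: PBr3 (0.4 equiv), Et2O, 0 °C; used at once without chromatography
Reagents that add atoms: phosphorus tribromide, BrP(Br)Br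
Why: Bromination of a primary allylic alcohol through its phosphite ester (SN2 by bromide) should give the conjugated E-cinnamyl bromide, which is also the thermodynamic allylic isomer.

**Step 6**
Reactants: 3 (R)-[3,4-bis(benzyloxy)phenyl][(2S)-oxiran-2-yl]methanol; 7 1-(benzyloxy)-4-[(1E)-3-bromoprop-1-en-1-yl]-2-methoxybenzene
Product: 8 (2S)-2-[(R)-[3,4-bis(benzyloxy)phenyl]({(2E)-3-[4-(benzyloxy)-3-methoxyphenyl]prop-2-en-1-yl}oxy)methyl]oxirane
Conditions: NaH (1.1 equiv) added to 3 and 7, n-Bu4NI (cat.), THF/DMF 4:1, −20 to 0 °C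
Reagents that add atoms: none
Why: Williamson ether synthesis: the alkoxide of 3 displaces bromide at the primary allylic carbon of 7 with no bond to the carbinol stereocentre broken, and forming the alkoxide cold in the presence of 7 should outrun Payne rearrangement.

**Step 7**
Reactants: 8 (2S)-2-[(R)-[3,4-bis(benzyloxy)phenyl]({(2E)-3-[4-(benzyloxy)-3-methoxyphenyl]prop-2-en-1-yl}oxy)methyl]oxirane
Product: 12 [(2S,3R,4R)-2-[3,4-bis(benzyloxy)phenyl]-4-{[4-(benzyloxy)-3-methoxyphenyl]methyl}oxolan-3-yl]methanol, via titanoxy radical 9 (not isolated), via cyclized benzylic radical 10 (not isolated), via benzylic organotitanium alkoxide 11 (not isolated)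
Conditions: Cp2TiCl2 (2.5 equiv), Zn dust (6 equiv), THF, rt; the green Cp2TiCl solution is added slowly to 8 (0.02 M in THF); then 1 M HCl
Reagents that add atoms: none
Why: Cp2TiCl (trivalent titanium, made in the flask from Cp2TiCl2 and Zn) opens the terminal oxirane by single-electron transfer towards the more substituted carbon, so the secondary β-titanoxy radical 9 sits on the future C3; 9 adds to the styrene-type alkene through the C2–O1–C5 tether, the benzylic radical 10 is reduced by a second Cp2TiCl to 11, and HCl protonates its C–Ti and O–Ti bonds. The closest known reaction type is the Nugent–RajanBabu reductive epoxide opening with radical cyclisation of epoxy allyl ethers to 3-(hydroxymethyl)oxolanes. The oxolane closes in the 5-exo-trig mode. Both new stereocentres are controlled by the C2 carbinol centre from step 2 through a chair-like Beckwith–Houk transition state: the C2 aryl group lies pseudo-equatorial, which should put the CH2OTi group at C3 trans to it, and the arylmethyl group at C4 should end cis to the C3 substituent and trans to the C2 aryl group. The step needs 5-exo over 6-endo closure and ring closure faster than reduction of 9 by Cp2TiCl (which would end in deoxygenation to an open-chain allyl ether); the aryl group on the alkene terminus secures the first by making the exo adduct a benzylic radical and speeds the addition, and slow addition of Cp2TiCl at high dilution secures the second. The oxirane stereocentre of 8 is erased in 9, so only the carbinol centre has to be enantiopure.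

**Step 8**
Reactants: 12 [(2S,3R,4R)-2-[3,4-bis(benzyloxy)phenyl]-4-{[4-(benzyloxy)-3-methoxyphenyl]methyl}oxolan-3-yl]methanol
Product: 13 [(2S,3R,4R)-2-[3,4-bis(benzyloxy)phenyl]-4-{[4-(benzyloxy)-3-methoxyphenyl]methyl}oxolan-3-yl]methyl acetate
Conditions: Ac2O, pyridine, DMAP (cat.), CH2Cl2, 0 °C to rt
Reagents that add atoms: acetic anhydride, CC(=O)OC(C)=O
Why: DMAP-catalysed acylation of the only free hydroxyl group (primary) should be clean and involves no stereocentre.

**Step 9**
Reactants: 13 [(2S,3R,4R)-2-[3,4-bis(benzyloxy)phenyl]-4-{[4-(benzyloxy)-3-methoxyphenyl]methyl}oxolan-3-yl]methyl acetate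
Product: 14 [(2S,3R,4R)-2-(3,4-dihydroxyphenyl)-4-[(4-hydroxy-3-methoxyphenyl)methyl]oxolan-3-yl]methyl acetate
Conditions: H2 (1 atm), 10% Pd/C, EtOAc, rt, monitored closely; filtration and concentration under argon
Reagents that add atoms: none
Why: Hydrogenolysis of the three aryl benzyl ethers over Pd/C in neutral ethyl acetate should stop at the free phenols, because aryl benzyl ethers are cleaved much faster than the cyclic benzylic C2–O1 bond, and the acetate and the three stereocentres are not affected.

**Compound list**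
1 | 3,4-bis(benzyloxy)benzaldehyde | O=Cc1ccc(OCc2ccccc2)c(OCc2ccccc2)c1 | starting material
2 | rac-1-[3,4-bis(benzyloxy)phenyl]prop-2-en-1-ol | OC(C=C)c1ccc(OCc2ccccc2)c(OCc2ccccc2)c1 | intermediate
3 | (R)-[3,4-bis(benzyloxy)phenyl][(2S)-oxiran-2-yl]methanol | O[C@@H]([C@@H]1CO1)c1ccc(OCc2ccccc2)c(OCc2ccccc2)c1 | intermediate
4 | 4-(benzyloxy)-3-methoxybenzaldehyde | COc1cc(C=O)ccc1OCc1ccccc1 | starting material
5 | ethyl (2E)-3-[4-(benzyloxy)-3-methoxyphenyl]prop-2-enoate | CCOC(=O)/C=C/c1ccc(OCc2ccccc2)c(OC)c1 | intermediate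
6 | (2E)-3-[4-(benzyloxy)-3-methoxyphenyl]prop-2-en-1-ol | OC/C=C/c1ccc(OCc2ccccc2)c(OC)c1 | intermediate
7 | 1-(benzyloxy)-4-[(1E)-3-bromoprop-1-en-1-yl]-2-methoxybenzene | BrC/C=C/c1ccc(OCc2ccccc2)c(OC)c1 | intermediate
8 | (2S)-2-[(R)-[3,4-bis(benzyloxy)phenyl]({(2E)-3-[4-(benzyloxy)-3-methoxyphenyl]prop-2-en-1-yl}oxy)methyl]oxirane | COc1cc(/C=C/CO[C@@H]([C@@H]2CO2)c2ccc(OCc3ccccc3)c(OCc3ccccc3)c2)ccc1OCc1ccccc1 | intermediate
9 | titanoxy radical (not isolated): carbon radical at the former oxirane CH of 8, with O–TiCp2Cl on the former oxirane CH2 | COc1cc(/C=C/CO[C@@H]([CH]CO[Ti](Cl)(C2C=CC=C2)C2C=CC=C2)c2ccc(OCc3ccccc3)c(OCc3ccccc3)c2)ccc1OCc1ccccc1 | intermediate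
10 | cyclized benzylic radical (not isolated): 2,3-trans-3,4-cis oxolane with the radical on the exocyclic benzylic carbon at C4 and CH2O–TiCp2Cl at C3 | COc1cc([CH][C@H]2CO[C@H](c3ccc(OCc4ccccc4)c(OCc4ccccc4)c3)[C@H]2CO[Ti](Cl)(C2C=CC=C2)C2C=CC=C2)ccc1OCc1ccccc1 | intermediate
11 | benzylic organotitanium alkoxide (not isolated): as 10, with the benzylic carbon bound to TiCp2Cl (tetravalent titanium) | COc1cc(C([Ti](Cl)(C2C=CC=C2)C2C=CC=C2)[C@H]2CO[C@H](c3ccc(OCc4ccccc4)c(OCc4ccccc4)c3)[C@H]2CO[Ti](Cl)(C2C=CC=C2)C2C=CC=C2)ccc1OCc1ccccc1 | intermediate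
12 | [(2S,3R,4R)-2-[3,4-bis(benzyloxy)phenyl]-4-{[4-(benzyloxy)-3-methoxyphenyl]methyl}oxolan-3-yl]methanol | COc1cc(C[C@H]2CO[C@H](c3ccc(OCc4ccccc4)c(OCc4ccccc4)c3)[C@H]2CO)ccc1OCc1ccccc1 | intermediate
13 | [(2S,3R,4R)-2-[3,4-bis(benzyloxy)phenyl]-4-{[4-(benzyloxy)-3-methoxyphenyl]methyl}oxolan-3-yl]methyl acetate | COc1cc(C[C@H]2CO[C@H](c3ccc(OCc4ccccc4)c(OCc4ccccc4)c3)[C@H]2COC(C)=O)ccc1OCc1ccccc1 | intermediate
14 | [(2S,3R,4R)-2-(3,4-dihydroxyphenyl)-4-[(4-hydroxy-3-methoxyphenyl)methyl]oxolan-3-yl]methyl acetate | COc1cc(C[C@H]2CO[C@H](c3ccc(O)c(O)c3)[C@H]2COC(C)=O)ccc1O | target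

**Total step count:** 9
**Longest linear sequence:** 7 steps (steps 3, 4, 5, 6, 7, 8, 9 from aldehyde 4)

**Steps most likely to fail**

Step 7. The 5-exo closure may give too much of the C4 epimer, because the cis preference between the C3 and C4 substituents is the weaker of the two controlling effects. Radical 9 may also be reduced by Cp2TiCl before it cyclises, which ends in loss of the oxygen. The fallback sets out from epoxy alcohol 3 and aldehyde 4 and comes back to the route at target 14. It changes the acceptor from the alkene to the alkyne, so that the radical step sets only C3 and C4 is set afterwards by hydrogenation. Aldehyde 4 is taken by Corey–Fuchs olefination (CBr4, PPh3, CH2Cl2) to 1-(benzyloxy)-4-(2,2-dibromoethenyl)-2-methoxybenzene F1. n-BuLi (2 equiv, THF, −78 °C) and then paraformaldehyde give 3-[4-(benzyloxy)-3-methoxyphenyl]prop-2-yn-1-ol F2, and PBr3 gives 1-(benzyloxy)-4-(3-bromoprop-1-yn-1-yl)-2-methoxybenzene F3. Williamson etherification of 3 with F3 under the conditions of step 6 gives the epoxy propargyl ether F4. Cp2TiCl (from Cp2TiCl2 and Zn, THF) then opens the oxirane and the radical closes 5-exo-dig onto the alkyne, the vinyl radical taking hydrogen from THF. This should give the 4-benzylidene oxolane alcohol F5 with the C3 substituent trans to the C2 aryl group; the alkene geometry does not matter. Acetylation (Ac2O, pyridine, DMAP) gives the benzylidene acetate F6. Hydrogenation over Pd/C in ethyl acetate should add hydrogen to the exocyclic alkene from the face opposite the adjacent C3 acetoxymethyl group, leaving the arylmethyl group cis to it, and should remove the three benzyl groups in the same operation to give 14.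

Step 2. The product is taken from a kinetic resolution, so its ee depends directly on the rate difference between the enantiomers, and the titanium Lewis acid may ionise the electron-rich benzylic carbinol. The fallback sets out from racemic alcohol 2; it comes back to the route at 3 and, for the epimeric material, at radical 9. It separates the two tasks. An enzymatic resolution with a lipase (Candida antarctica lipase B, Novozym 435, vinyl acetate, MTBE, rt) should acylate the (R)-enantiomer (Kazlauskas rule with the aryl group as the large substituent) to (R)-1-[3,4-bis(benzyloxy)phenyl]prop-2-en-1-yl acetate F8. This leaves (S)-1-[3,4-bis(benzyloxy)phenyl]prop-2-en-1-ol F7, whose ee can be raised by running past half conversion. Hydroxyl-directed epoxidation of F7 with mCPBA (NaHCO3, CH2Cl2, 0 °C) gives 3 together with its oxirane epimer (R)-[3,4-bis(benzyloxy)phenyl][(2R)-oxiran-2-yl]methanol F9. The mixture need not be separated: etherification as in step 6 gives 8 and its oxirane epimer F10, and both open to the same radical 9 in step 7.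

Step 6. The epoxy alkoxide may undergo Payne rearrangement before it is alkylated, and the electron-rich cinnamyl bromide 7 may decompose or react in the SN2' sense. The fallback sets out from allylic alcohol 6 and epoxy alcohol 3 and comes back to the route at 8. It avoids both the free alkoxide and the bromide by a palladium-catalysed allylic etherification. Alcohol 6 is acetylated (Ac2O, pyridine, DMAP) to (2E)-3-[4-(benzyloxy)-3-methoxyphenyl]prop-2-en-1-yl acetate F11. The zinc alkoxide of 3 (Et2Zn, 0.5 equiv, THF) is then coupled with F11 using Pd(OAc)2 (reduced in the flask to zerovalent palladium), 2-(di-tert-butylphosphino)biphenyl and NH4OAc (cat.) in THF at rt. Attack of the alkoxide at the less substituted terminus of the aryl-substituted π-allyl palladium intermediate should give the linear E-ether 8 with the carbinol centre untouched.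

**Further compounds**
F1 | step 7 | 1-(benzyloxy)-4-(2,2-dibromoethenyl)-2-methoxybenzene | COc1cc(C=C(Br)Br)ccc1OCc1ccccc1
F2 | step 7 | 3-[4-(benzyloxy)-3-methoxyphenyl]prop-2-yn-1-ol | COc1cc(C#CCO)ccc1OCc1ccccc1
F3 | step 7 | 1-(benzyloxy)-4-(3-bromoprop-1-yn-1-yl)-2-methoxybenzene | COc1cc(C#CCBr)ccc1OCc1ccccc1
F4 | step 7 | (2S)-2-[(R)-[3,4-bis(benzyloxy)phenyl]({3-[4-(benzyloxy)-3-methoxyphenyl]prop-2-yn-1-yl}oxy)methyl]oxirane | COc1cc(C#CCO[C@@H]([C@@H]2CO2)c2ccc(OCc3ccccc3)c(OCc3ccccc3)c2)ccc1OCc1ccccc1
F5 | step 7 | [(2S,3R)-2-[3,4-bis(benzyloxy)phenyl]-4-{[4-(benzyloxy)-3-methoxyphenyl]methylidene}oxolan-3-yl]methanol | COc1cc(C=C2CO[C@H](c3ccc(OCc4ccccc4)c(OCc4ccccc4)c3)[C@H]2CO)ccc1OCc1ccccc1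
F6 | step 7 | [(2S,3R)-2-[3,4-bis(benzyloxy)phenyl]-4-{[4-(benzyloxy)-3-methoxyphenyl]methylidene}oxolan-3-yl]methyl acetate | COc1cc(C=C2CO[C@H](c3ccc(OCc4ccccc4)c(OCc4ccccc4)c3)[C@H]2COC(C)=O)ccc1OCc1ccccc1
F7 | step 2 | (S)-1-[3,4-bis(benzyloxy)phenyl]prop-2-en-1-ol | O[C@@H](C=C)c1ccc(OCc2ccccc2)c(OCc2ccccc2)c1
F8 | step 2 | (R)-1-[3,4-bis(benzyloxy)phenyl]prop-2-en-1-yl acetate | CC(=O)O[C@H](C=C)c1ccc(OCc2ccccc2)c(OCc2ccccc2)c1
F9 | step 2 | (R)-[3,4-bis(benzyloxy)phenyl][(2R)-oxiran-2-yl]methanol | O[C@@H]([C@H]1CO1)c1ccc(OCc2ccccc2)c(OCc2ccccc2)c1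
F10 | step 2 | (2R)-2-[(R)-[3,4-bis(benzyloxy)phenyl]({(2E)-3-[4-(benzyloxy)-3-methoxyphenyl]prop-2-en-1-yl}oxy)methyl]oxirane | COc1cc(/C=C/CO[C@@H]([C@H]2CO2)c2ccc(OCc3ccccc3)c(OCc3ccccc3)c2)ccc1OCc1ccccc1
F11 | step 6 | (2E)-3-[4-(benzyloxy)-3-methoxyphenyl]prop-2-en-1-yl acetate | CC(=O)OC/C=C/c1ccc(OCc2ccccc2)c(OC)c1
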